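The numbers in the tables come from a simulation on assumed constants; the scatter is artificial.

Two questions stand over this row of flasks: what share of the product is target, and how that share runs as the charge grows more concentrated.

| flask | substrate | partner | initiator | remark | time |
|---|---|---|---|---|---|
| amber | 0.050 M | 4 equiv | 0.34 mol% | run made earlier |  |
| Friday's | 0.050 M | 4.00 equiv | 0.5 mol% |  | 30 min |
| Sunday's | 0.060 M | 4.00 equiv | 0.5 mol% |  | 30 min |
| Thursday's | 0.10 M | 4.00 equiv | 0.5 mol% |  | 30 min |
| Wednesday's | 0.15 M | 4.00 equiv | 0.5 mol% |  | 30 min |
| Tuesday's | 0.25 M | 4.00 equiv | 0.5 mol% |  | 30 min |

amber run (percent of the substrate charged)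

| time / min | target / % | side product / % | substrate / % |
|---|---|---|---|
| 0.500 | 1.2 | 0 | 98.3 |
| 0.833 | 2.8 | 0 | 97.9 |
| 1.33 | 4.5 | 0 | 96.3 |
| 2.00 | 5.4 | 0.3 | 94.3 |
| 4.00 | 10.5 | 1.4 | 88.6 |
| 6.00 | 14.7 | 2.3 | 83.5 |

(readings scatter by 0.5 percentage points)

- a species is counted by the substrate in it: one side product counts as two
- the earlier runs were read with a standard deviation of 0.5 percentage points
- "hardly changes" means that all values lie within two and a half points (for a concentration: within two and a half percent of the largest)
- no earlier run changes the charge of initiator; that part of a forecast is a guess

* share of target in all that became target or side product for Friday's, Sunday's, Thursday's, Wednesday's, Tuesday's, in this order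
* how the row runs (rises all the way / falls all the way / rises, then falls / falls, then rises / hardly changes)

Let a, p and o be substrate, target and side product as fractions of the charge. In the amber run the side product appears with a lag, and it holds two substrates, so target + substrate is its likely origin. The natural zero of the scale is the even split, o = p. While a stays near one, target loses to substrate in a pseudo-first-order way and p grows in a straight line, so o grows with the square of the time. The factor two of the count cancels the factor from integrating that line, which leaves o/p = t/T. Pooling the amber readings at 4.00 min and 6.00 min gives this parity time, the time at which the even split arrives with a held near one, as 35.2 min. It is a rough reading, since the side-product values of 1.4% and 2.3% carry a scatter of 0.5 percentage points.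

The first objection is that the loading of 0.5 mol% was never run. However, the speed of target formation cancels from o/p, so that guess enters through a.

The second objection is that a does not stay near one for 30 min. The amber substrate falls at about 0.0301 min⁻¹, which puts a near 40.6% at the end and 65.9% on average. The side path's clock therefore slows, o/p becomes 0.562, and my share for Friday's is 64.0%.

The third objection concerns concentration. T should shrink with the charge, to 7.04 min for Tuesday's, which gives 26.3% on the same substrate curve. That curve is itself doubtful, because no earlier run varies concentration, and a faster chain in Tuesday's flask would raise this share.

The forecast gives 60%, 56%, 44%, 34% and 24%, and says the row falls all the way, on the ground that “The side path is bimolecular, so its weight should grow with concentration while target formation stays roughly pseudo-first-order.”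

The flasks give 68.8%, 65.8%, 57.4%, 51.2% and 44.2%, and the row falls all the way. The shape holds, but Tuesday's stands 20 points above the forecast.

    initiator → 2 initiating radical (k = 0.0170 min⁻¹)
    substrate + initiating radical → capped initiator + first chain carrier (k = 82000 M⁻¹ s⁻¹)
    partner + first chain carrier ⇌ target + second chain carrier (K = 0.320, k = 18000 M⁻¹ s⁻¹)
    substrate + second chain carrier → by-product + first chain carrier (k = 2.30 × 10⁵ M⁻¹ min⁻¹)
    2 second chain carrier → ended chains (k = 2.80 × 10⁶ M⁻¹ s⁻¹)
    substrate + target → side product (k = 0.460 M⁻¹ min⁻¹)

Read backwards, T turns o/p into the time that substrate and target effectively shared. From the constant of the last step, T is 43.5 min for Friday's and 8.70 min for Tuesday's, so this shared time is 19.7 min of the 30 min for Friday's and 11.0 min for Tuesday's, where 3.34% of the substrate remains. Tuesday's time over Friday's is 0.558, a ratio from which the amber reading of T cancels. Tuesday's target keeps that long a company with substrate because two second chain carriers meet and form ended chains. Without that step the same flask gives 96.6% instead of 44.2%, a shared time of about 0.310 min.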